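**Retrosynthetic overview**
- The dihydropyran is opened at the benzylic O1–C2 bond. The last step is an enantioselective acid-catalysed ring closure of an acyclic 4-hydroxystyrenyl aldehyde through a p-quinone methide; it makes the C–O bond, the ring and both stereocentres.
- The acyclic aldehyde is cut at C4–C5: α-allylation of (6-acetyl-5-hydroxybenzofuran-2-yl)acetaldehyde (as its enamine) with a symmetrical bis-allylic diacetate made from vanillin and diethyl malonate.
- The benzofuran comes from a bromohydroquinone ketone and a C4 enyne by Sonogashira coupling and 5-endo O-cyclisation.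
- Ring order: benzofuran first, dihydropyran last.

Assumption: the sense of induction of the chiral acid in step 9 cannot be predicted with confidence; the enantiomer that gives the (2R,3S) product on screening is used.

**Step 1**
Reactants: 1 2-bromo-1,4-dimethoxybenzene
Product: 2 1-(4-bromo-2,5-dimethoxyphenyl)ethanone
Conditions: AcCl (1.2 equiv), AlCl3 (1.3 equiv), CH2Cl2, 0 °C to rt
Reagents that add atoms: acetyl chloride, CC(Cl)=O
Why: Friedel–Crafts acylation goes para to bromine and ortho to a methoxy group, the only methoxy-activated position not flanked by Br, which fixes the 1-acetyl-2,5-dioxy-4-bromo pattern; no stereocentre.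

**Step 2**
Reactants: 2 1-(4-bromo-2,5-dimethoxyphenyl)ethanone
Product: 3 1-(4-bromo-2,5-dihydroxyphenyl)ethanone
Conditions: BBr3 (3.5 equiv), CH2Cl2, −78 °C to rt; then H2O
Reagents that add atoms: none
Why: Lewis-acid O-demethylation with BBr3 cleaves both aryl methyl ethers while the aryl bromide and the ketone are inert.

**Step 3**
Reactants: 3 1-(4-bromo-2,5-dihydroxyphenyl)ethanone; 4 (Z)-1-methoxybut-1-en-3-yne (2.5 equiv)
Product: 6 1-{5-hydroxy-2-[(Z)-2-methoxyethenyl]-1-benzofuran-6-yl}ethanone, via alkynylphenol 5 (not isolated)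
Conditions: PdCl2(PPh3)2 (5 mol%), CuI (5 mol%), Et3N, DMF, 80 °C, argon
Reagents that add atoms: none
Why: Sonogashira coupling of the acetyl-activated aryl bromide is followed in the same pot by copper/base-promoted 5-endo-dig addition of the only ortho hydroxyl to the alkyne (C–O bond), giving the 5-hydroxy-6-acetylbenzofuran; the enol ether tolerates the basic medium.

**Step 4**
Reactants: 6 1-{5-hydroxy-2-[(Z)-2-methoxyethenyl]-1-benzofuran-6-yl}ethanone
Product: 7 2-(6-acetyl-5-hydroxy-1-benzofuran-2-yl)acetaldehyde
Conditions: 2 M aq. HCl, THF, 0 °C to rt; used crude at once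
Reagents that add atoms: water, O
Why: acid-catalysed enol ether hydrolysis (C-protonation, hemiacetal collapse) unmasks the arylacetaldehyde without touching phenol, ketone or benzofuran.

**Step 5**
Reactants: 8 vanillin (4-hydroxy-3-methoxybenzaldehyde); 9 diethyl malonate
Product: 10 diethyl 2-[(4-hydroxy-3-methoxyphenyl)methylidene]propanedioate
Conditions: piperidine (10 mol%), AcOH (10 mol%), toluene, reflux, Dean–Stark
Reagents that add atoms: none
Why: Knoevenagel condensation of a non-enolisable aryl aldehyde with an active methylene compound, driven by water removal.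

**Step 6**
Reactants: 10 diethyl 2-[(4-hydroxy-3-methoxyphenyl)methylidene]propanedioate
Product: 11 2-[(4-hydroxy-3-methoxyphenyl)methylidene]propane-1,3-diol
Conditions: diisobutylaluminium hydride (7 equiv), CH2Cl2/toluene, −78 to 0 °C; aq. potassium sodium tartrate
Reagents that add atoms: none
Why: DIBAL-H 1,2-reduction of both conjugated esters, as in the ferulate-to-coniferyl alcohol reduction, where the aluminium phenoxide makes the alkene electron-rich and disfavours conjugate reduction.

**Step 7**
Reactants: 11 2-[(4-hydroxy-3-methoxyphenyl)methylidene]propane-1,3-diol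
Product: 12 2-[(4-hydroxy-3-methoxyphenyl)methylidene]propane-1,3-diyl diacetate
Conditions: immobilised Candida antarctica lipase B, vinyl acetate (6 equiv), MTBE/THF, 35 °C
Reagents that add atoms: vinyl acetate, CC(=O)OC=C
Why: lipase-catalysed transesterification acetylates both primary allylic alcohols and leaves the phenol free, and is irreversible because the vinyl alcohol tautomerises to acetaldehyde.

**Step 8**
Reactants: 7 2-(6-acetyl-5-hydroxy-1-benzofuran-2-yl)acetaldehyde; 12 2-[(4-hydroxy-3-methoxyphenyl)methylidene]propane-1,3-diyl diacetate (2.0 equiv)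
Product: 15 4-(6-acetyl-5-hydroxy-1-benzofuran-2-yl)-2-[(4-hydroxy-3-methoxyphenyl)methylidene]-5-oxopentyl acetate (E/Z mixture; racemic), via enamine 13 (not isolated), via C-allylated enamine 14 (not isolated)
Conditions: pyrrolidine (1.05 equiv), 4 Å MS, THF, 0 °C; then 12, Pd(PPh3)4 (5 mol%), THF, 0 °C to rt; then aq. AcOH/NaOAc, rt
Reagents that add atoms: water, O; pyrrolidine, C1CCNC1 (its atoms are held only in 13 and 14 and leave again on hydrolysis)
Why: Tsuji–Trost allylic alkylation of a preformed aldehyde enamine, in which zerovalent palladium ionises one acetate of 12 and the enamine β-carbon attacks the unsubstituted allyl terminus; excess 12 limits double substitution, and the stereocentre formed next to the aldehyde is racemic and is erased in step 9.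

**Step 9**
Reactants: 15 4-(6-acetyl-5-hydroxy-1-benzofuran-2-yl)-2-[(4-hydroxy-3-methoxyphenyl)methylidene]-5-oxopentyl acetate
Product: 17 [(2R,3S)-5-(6-acetyl-5-hydroxy-1-benzofuran-2-yl)-2-(4-hydroxy-3-methoxyphenyl)-3,4-dihydro-2H-pyran-3-yl]methyl acetate (propolis-benzofuran A), via p-quinone methide 16 (not isolated)
Conditions: 3,3′-bis(2,4,6-triisopropylphenyl)-1,1′-binaphthyl-2,2′-diyl N-triflylphosphoramide (10 mol%, with the enantiomer chosen to give the (2R,3S) product 17), 5 Å MS, toluene (0.02 M), −40 °C; Et3N quench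
Reagents that add atoms: none
Why: Proposed new method: an enantioconvergent chiral Brønsted acid-catalysed protonative oxa-cyclisation (formal asymmetric Markovnikov addition of the aldehyde/enol oxygen across a 4-hydroxystyrene), in which the acid protonates the vinylphenol at the carbon bearing CH2OAc to give p-quinone methide 16 held in a chiral ion pair, a reversible step through which both alkene isomers and both C3 epimers interconvert while C5 is planarised by enolisation; the carbonyl (enol) oxygen then closes onto the methide carbon through a chair transition state with aryl and CH2OAc equatorial (hence 2,3-trans), the chiral anion selecting the epimer that becomes C3-(S) (Curtin–Hammett), and loss of the C5 proton gives the benzofuran-conjugated enol ether; the closest known reaction types are chiral phosphoric-acid-type catalysed asymmetric intramolecular hydroalkoxylation of alkenes, catalytic asymmetric 1,6-additions to p-quinone methides generated in situ, and the achiral acid-catalysed cyclisation of γ,δ-unsaturated carbonyl compounds to 3,4-dihydro-2H-pyrans.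

**Compound list**
1 | 2-bromo-1,4-dimethoxybenzene | COc1ccc(OC)c(Br)c1 | starting material
2 | 1-(4-bromo-2,5-dimethoxyphenyl)ethanone | CC(=O)c1cc(OC)c(Br)cc1OC | intermediate
3 | 1-(4-bromo-2,5-dihydroxyphenyl)ethanone | CC(=O)c1cc(O)c(Br)cc1O | intermediate
4 | (Z)-1-methoxybut-1-en-3-yne | CO/C=C\C#C | starting material
5 | 1-{2,5-dihydroxy-4-[(Z)-4-methoxybut-3-en-1-yn-1-yl]phenyl}ethanone (not isolated) | CO/C=C\C#Cc1cc(O)c(C(C)=O)cc1O | intermediate
6 | 1-{5-hydroxy-2-[(Z)-2-methoxyethenyl]-1-benzofuran-6-yl}ethanone | CO/C=C\c1cc2cc(O)c(C(C)=O)cc2o1 | intermediate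
7 | 2-(6-acetyl-5-hydroxy-1-benzofuran-2-yl)acetaldehyde | CC(=O)c1cc2oc(CC=O)cc2cc1O | intermediate
8 | vanillin (4-hydroxy-3-methoxybenzaldehyde) | COc1cc(C=O)ccc1O | starting material
9 | diethyl malonate | CCOC(=O)CC(=O)OCC | starting material
10 | diethyl 2-[(4-hydroxy-3-methoxyphenyl)methylidene]propanedioate | CCOC(=O)C(=Cc1ccc(O)c(OC)c1)C(=O)OCC | intermediate
11 | 2-[(4-hydroxy-3-methoxyphenyl)methylidene]propane-1,3-diol | COc1cc(C=C(CO)CO)ccc1O | intermediate
12 | 2-[(4-hydroxy-3-methoxyphenyl)methylidene]propane-1,3-diyl diacetate | COc1cc(C=C(COC(C)=O)COC(C)=O)ccc1O | intermediate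
13 | 1-{5-hydroxy-2-[(E)-2-(pyrrolidin-1-yl)ethenyl]-1-benzofuran-6-yl}ethanone (not isolated) | CC(=O)c1cc2oc(/C=C/N3CCCC3)cc2cc1O | intermediate
14 | 4-(6-acetyl-5-hydroxy-1-benzofuran-2-yl)-2-[(4-hydroxy-3-methoxyphenyl)methylidene]-5-(pyrrolidin-1-yl)pent-4-en-1-yl acetate (alkene isomer mixture; not isolated) | CC(=O)OCC(=Cc1ccc(O)c(OC)c1)CC(=CN1CCCC1)c1cc2cc(O)c(C(C)=O)cc2o1 | intermediate
15 | 4-(6-acetyl-5-hydroxy-1-benzofuran-2-yl)-2-[(4-hydroxy-3-methoxyphenyl)methylidene]-5-oxopentyl acetate (E/Z mixture; racemic at C4) | CC(=O)OCC(=Cc1ccc(O)c(OC)c1)CC(C=O)c1cc2cc(O)c(C(C)=O)cc2o1 | intermediate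
16 | (2R)-4-(6-acetyl-5-hydroxy-1-benzofuran-2-yl)-2-[(3-methoxy-4-oxocyclohexa-2,5-dien-1-ylidene)methyl]-5-oxopentyl acetate (p-quinone methide; C4 epimers; not isolated) | COC1=CC(=C[C@H](COC(C)=O)CC(C=O)c2cc3cc(O)c(C(C)=O)cc3o2)C=CC1=O | intermediate
17 | [(2R,3S)-5-(6-acetyl-5-hydroxy-1-benzofuran-2-yl)-2-(4-hydroxy-3-methoxyphenyl)-3,4-dihydro-2H-pyran-3-yl]methyl acetate (propolis-benzofuran A; aryl and CH2OAc trans) | COc1cc([C@@H]2OC=C(c3cc4cc(O)c(C(C)=O)cc4o3)C[C@H]2COC(C)=O)ccc1O | target

**Totals**
Total steps: 9. Longest linear sequence: 6 (steps 1, 2, 3, 4, 8, 9).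

**Steps most likely to fail**

Step 9 (the new asymmetric ring closure). The risks are acid-induced loss of the allylic acetate (vinylogous quinone methide) instead of C-protonation, Friedel–Crafts closure of 16 onto benzofuran C3, and low enantiomeric excess if the two alkene isomers of 15 are protonated with opposite sense and do not equilibrate. The fallback sets out from 15 and comes back at 17. Compound 15 is cyclised with an achiral acid (diphenyl hydrogen phosphate, 10 mol%, toluene, 0 °C), the established acid cyclisation of a γ,δ-unsaturated carbonyl compound to a 3,4-dihydro-2H-pyran, to give racemic trans-[5-(6-acetyl-5-hydroxy-1-benzofuran-2-yl)-2-(4-hydroxy-3-methoxyphenyl)-3,4-dihydro-2H-pyran-3-yl]methyl acetate F1. This is resolved by preparative supercritical-fluid chromatography on an amylose tris(3,5-dimethylphenylcarbamate) phase; the (2R,3S) fraction is 17 and the (2S,3R)-enantiomer F2 is discarded.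

Step 8 (union of the two halves). Both partners are bifunctional, so double substitution of 12 and a second allylation at the aldehyde α-carbon are possible, and pyrrolidine can start aldol chemistry at the ortho-hydroxyacetyl group. The fallback sets out from 11 (with 7) and comes back at 15; it uses a mono-functional electrophile and no palladium. Diol 11 is mono-acetylated (same lipase, 1.05 equiv vinyl acetate) to 3-hydroxy-2-[(4-hydroxy-3-methoxyphenyl)methylidene]propyl acetate F3 (either alkene isomer serves). Appel bromination (CBr4, PPh3, CH2Cl2, −20 °C) gives 3-bromo-2-[(4-hydroxy-3-methoxyphenyl)methylidene]propyl acetate F4, used at once. F4 alkylates enamine 13 (made from 7 as in step 8) under Stork conditions in MeCN at −20 °C to give 14, which is hydrolysed with aqueous AcOH/NaOAc to 15.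

Step 3 (coupling and annulation on the unprotected bromohydroquinone). The phenoxide slows oxidative addition, the hydroquinone can be oxidised, and the enyne can oligomerise. The fallback sets out from 3 and comes back at 6; it separates coupling from annulation. Compound 3 is acetylated (Ac2O, pyridine) to 2-acetyl-5-bromobenzene-1,4-diyl diacetate F5. Sonogashira coupling of this electron-poor bromide with 4 (PdCl2(PPh3)2, CuI, Et3N, THF, 60 °C) gives 2-acetyl-5-[(Z)-4-methoxybut-3-en-1-yn-1-yl]benzene-1,4-diyl diacetate F6. K2CO3 in MeOH with CuI (10 mol%) at 50 °C removes both acetates and closes the furan ring to give 6.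

**Further compounds**
F1 | step 9 | racemic trans-[5-(6-acetyl-5-hydroxy-1-benzofuran-2-yl)-2-(4-hydroxy-3-methoxyphenyl)-3,4-dihydro-2H-pyran-3-yl]methyl acetate (1:1 mixture of the two enantiomers) | COc1cc([C@@H]2OC=C(c3cc4cc(O)c(C(C)=O)cc4o3)C[C@H]2COC(C)=O)ccc1O.COc1cc([C@H]2OC=C(c3cc4cc(O)c(C(C)=O)cc4o3)C[C@@H]2COC(C)=O)ccc1O
F2 | step 9 | [(2S,3R)-5-(6-acetyl-5-hydroxy-1-benzofuran-2-yl)-2-(4-hydroxy-3-methoxyphenyl)-3,4-dihydro-2H-pyran-3-yl]methyl acetate | COc1cc([C@H]2OC=C(c3cc4cc(O)c(C(C)=O)cc4o3)C[C@@H]2COC(C)=O)ccc1O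
F3 | step 8 | 3-hydroxy-2-[(4-hydroxy-3-methoxyphenyl)methylidene]propyl acetate (E/Z mixture) | COc1cc(C=C(CO)COC(C)=O)ccc1O
F4 | step 8 | 3-bromo-2-[(4-hydroxy-3-methoxyphenyl)methylidene]propyl acetate (E/Z mixture) | COc1cc(C=C(CBr)COC(C)=O)ccc1O
F5 | step 3 | 2-acetyl-5-bromobenzene-1,4-diyl diacetate | CC(=O)Oc1cc(C(C)=O)c(OC(C)=O)cc1Br
F6 | step 3 | 2-acetyl-5-[(Z)-4-methoxybut-3-en-1-yn-1-yl]benzene-1,4-diyl diacetate | CO/C=C\C#Cc1cc(OC(C)=O)c(C(C)=O)cc1OC(C)=O
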